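**Retrosynthetic overview**

1. The last C–C bond made is the C8–C9 single bond of the C7=C8–C9=C10 diene. It is formed from two triple bonds (C7≡C8 of a ring A 6-ethynyl-5,6-diol and C9≡C10 of a methyl-capped C29 polyenyne) by titanium-mediated reductive alkyne–alkyne cross-coupling, which also sets both E double bonds.
2. Enabling feature: on ring A (C1–C6) the C5 hydroxyl and the C7–C8 arm on C6 are cis (5R,6R). The C5 alkoxide is therefore homopropargylic to C7≡C8 and can chelate titanium only on C7, which forces the new bond to terminal C8. C6 is fully substituted, and C9 carries only a methyl while C10 carries the polyene.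
3. The C29 fragment comes from a Wittig reaction at C11'=C12' (furanoid C15 aldehyde plus C14 phosphonium salt); the C14 unit comes from a Horner–Wadsworth–Emmons reaction at C11=C12 on the C10 dialdehyde.
4. Ring C (the 2,5-dihydrofuran O–C5'–C6'=C7'–C8') is closed by gold-catalysed 5-endo cyclisation of a C5'-hydroxy allene. The allene comes from SN2' hydride opening of an alkynyl oxirane, so C8' is set by centre-to-axis-to-centre transfer.
5. Rings A and B both come from (4R,6R)-actinol through one allylic alcohol; enantiomeric tartrates in Sharpless epoxidation set C5/C6 (syn oxirane, then anti hydrolysis) and C5'/C6' (anti oxirane). Ring order: both carbocycles from the chiral pool, then ring C (step 14), none later.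

Key step: step 21

Assumption: the target is read as the all-E (3S,5R,6R,3'S,5'R,8'S) compound, carotenoid numbering is used (ring A = C1–C6 of the triol end, ring B = C1'–C6', ring C = the dihydrofuran), "up" means the ring face of the C5 and C5' oxygens with the C3 and C3' oxygens "down", and 1, 13, 18 and 20 are taken as purchasable.

**Route**

Step 1
Reactants: 1 (4R,6R)-actinol
Product: 2 TBS ether of actinol
Conditions: TBSCl, imidazole, DMF, rt
Reagents that add atoms: tert-butyldimethylsilyl chloride, CC(C)(C)[Si](C)(C)Cl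
Why: Imidazole-promoted silylation of the only hydroxyl; no stereocentre is touched.

Step 2
Reactants: 2 TBS ether of actinol
Product: 3 enol triflate
Conditions: LiN(i-Pr)2, THF, −78 °C; then PhNTf2, −78 °C → rt
Reagents that add atoms: N-phenylbis(trifluoromethanesulfonimide), O=S(=O)(N(c1ccccc1)S(=O)(=O)C(F)(F)F)C(F)(F)F
Why: Enolisation is possible only at the methyl-bearing α-carbon because the other α-carbon is quaternary, and O-triflation of the lithium enolate should give one enol triflate; the methyl-bearing stereocentre is erased on purpose and the silyloxy-bearing one is untouched.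

Step 3
Reactants: 3 enol triflate
Product: 4 methyl cyclohexenecarboxylate
Conditions: Pd(OAc)2 (5 mol%), PPh3 (10 mol%), CO (1 atm), MeOH, Et3N, DMF, 60 °C
Reagents that add atoms: carbon monoxide, [C-]#[O+]; methanol, CO
Why: Palladium-catalysed methoxycarbonylation of an enol triflate (oxidative addition, CO insertion, methanolysis) is routine for tetrasubstituted cyclohexenyl triflates and installs C7.

Step 4
Reactants: 4 methyl cyclohexenecarboxylate
Product: 5 allylic alcohol
Conditions: i-Bu2AlH (2.5 equiv), CH2Cl2, −78 → 0 °C; aqueous Rochelle salt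
Reagents that add atoms: none
Why: 1,2-Reduction of the conjugated ester by i-Bu2AlH should give the primary allylic alcohol needed for directed epoxidation.

Step 5
Reactants: 5 allylic alcohol
Product: 6 syn epoxy alcohol
Conditions: Ti(OiPr)4 (0.2 equiv), L-(+)-diethyl tartrate (0.25 equiv), t-BuOOH, 4 Å molecular sieves, CH2Cl2, −20 °C
Reagents that add atoms: tert-butyl hydroperoxide, CC(C)(C)OO
Why: Sharpless asymmetric epoxidation, in which the titanium tartrate bound to the primary allylic alcohol chooses the alkene face; L-(+)-tartrate should deliver oxygen to the face carrying the silyloxy group, setting C5 and C6 of ring A as the syn oxirane.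

Step 6
Reactants: 6 syn epoxy alcohol
Product: 7 syn epoxy aldehyde
Conditions: (n-Pr4N)RuO4 (5 mol%), N-methylmorpholine N-oxide, 4 Å molecular sieves, CH2Cl2, rt
Reagents that add atoms: none
Why: Ley–Griffith oxidation takes the primary alcohol to the aldehyde under neutral conditions that leave oxirane and silyl ether intact.

Step 7
Reactants: 7 syn epoxy aldehyde
Product: 8 syn alkynyl oxirane
Conditions: dimethyl (1-diazo-2-oxopropyl)phosphonate, K2CO3, MeOH, 0 °C → rt
Reagents that add atoms: dimethyl (1-diazo-2-oxopropyl)phosphonate, COP(=O)(OC)C(=[N+]=[N-])C(C)=O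
Why: Ohira–Bestmann homologation converts the aldehyde into the terminal alkyne (C7≡C8); the carbon next to the carbonyl is a quaternary oxirane carbon, so nothing can epimerise.

Step 8
Reactants: 8 syn alkynyl oxirane
Product: 9 ring A ethynyl diol
Conditions: HClO4 (cat.), THF/H2O 3:1, 0 °C
Reagents that add atoms: water, O
Why: Acid-catalysed anti hydrolysis of the oxirane, in which water should attack C5 (the tertiary carbon that is neither propargylic nor flanked by the gem-dimethyl group) with inversion; this places the new C5 hydroxyl trans to the C6 hydroxyl and cis to the ethynyl group.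

Step 9
Reactants: 5 allylic alcohol
Product: 10 anti epoxy alcohol
Conditions: Ti(OiPr)4 (0.2 equiv), D-(−)-diethyl tartrate (0.25 equiv), t-BuOOH, 4 Å molecular sieves, CH2Cl2, −20 °C
Reagents that add atoms: tert-butyl hydroperoxide, CC(C)(C)OO
Why: Sharpless asymmetric epoxidation with the enantiomeric tartrate should deliver oxygen to the face opposite the silyloxy group, setting the C5'–O bond in the configuration kept in ring C.

Step 10
Reactants: 10 anti epoxy alcohol
Product: 11 anti epoxy aldehyde
Conditions: (n-Pr4N)RuO4 (5 mol%), N-methylmorpholine N-oxide, 4 Å molecular sieves, CH2Cl2, rt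
Reagents that add atoms: none
Why: Ley–Griffith oxidation as in step 6.

Step 11
Reactants: 11 anti epoxy aldehyde
Product: 12 anti alkynyl oxirane
Conditions: dimethyl (1-diazo-2-oxopropyl)phosphonate, K2CO3, MeOH, 0 °C → rt
Reagents that add atoms: dimethyl (1-diazo-2-oxopropyl)phosphonate, COP(=O)(OC)C(=[N+]=[N-])C(C)=O
Why: Ohira–Bestmann homologation as in step 7, giving C7'≡C8'.

Step 12
Reactants: 12 anti alkynyl oxirane; 13 ethyl but-2-ynoate
Product: 14 epoxy enynoate
Conditions: Pd(OAc)2 (3 mol%), tris(2,6-dimethoxyphenyl)phosphine (3 mol%), THF, rt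
Reagents that add atoms: none
Why: Palladium-catalysed cross-addition of a terminal (donor) alkyne C–H across an alkynoate (acceptor) is a known atom-economic enyne synthesis; syn addition of alkynyl and hydrogen places the alkynyl group trans to the ester, giving the (E)-2-en-4-ynoate with the C9' methyl in place.

Step 13
Reactants: 14 epoxy enynoate
Product: 15 allenic diol
Conditions: i-Bu2AlH (5 equiv), CH2Cl2, −78 → 0 °C; aqueous Rochelle salt
Reagents that add atoms: none
Why: i-Bu2AlH reduces the ester to the allylic alcohol and opens the alkynyl oxirane in the SN2' sense, a reduction with close precedent on alkynyl oxiranes of this ring type; hydride should be delivered to C8' from aluminium bound to the oxirane oxygen (syn to the breaking C6'–O bond), which fixes the (R) allene axis with H8' on the face of the retained C5' hydroxyl.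

Step 14
Reactants: 15 allenic diol
Product: 16 dihydrofuran allylic alcohol
Conditions: AuCl3 (5 mol%), THF, 0 °C → rt
Reagents that add atoms: none
Why: Gold-catalysed 5-endo cycloisomerisation of an α-hydroxyallene to a 2,5-dihydrofuran with axis-to-centre transfer; the C5' oxygen attacks C8' in the plane of C5'/C6'/C7', so the C8' substituents keep their faces and the side chain ends cis to the C5' methyl (8'S).

Step 15
Reactants: 16 dihydrofuran allylic alcohol
Product: 17 furanoid C15 aldehyde
Conditions: MnO2, CH2Cl2, rt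
Reagents that add atoms: none
Why: MnO2 oxidises only the primary allylic alcohol, under neutral conditions that do not touch the acid-sensitive allylic ether at C8'.

Step 16
Reactants: 18 1-bromobut-2-yne
Product: 19 diethyl but-2-yn-1-ylphosphonate
Conditions: P(OEt)3, neat, 120 °C
Reagents that add atoms: triethyl phosphite, CCOP(OCC)OCC
Why: Michaelis–Arbuzov reaction of a primary propargylic bromide.

Step 17
Reactants: 19 diethyl but-2-yn-1-ylphosphonate; 20 C10 dialdehyde (2.5 equiv)
Product: 21 C14 tetraenynal
Conditions: NaN(SiMe3)2, THF, −78 °C; anion added to 20, −78 → 0 °C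
Reagents that add atoms: none
Why: Horner–Wadsworth–Emmons olefination with a propargylic phosphonate anion is E-selective at C11=C12, and slow addition to an excess of the symmetrical dialdehyde should limit double olefination.

Step 18
Reactants: 21 C14 tetraenynal
Product: 22 C14 tetraenynol
Conditions: NaBH4, MeOH/THF, 0 °C
Reagents that add atoms: none
Why: NaBH4 reduces the polyenal 1,2-selectively to the allylic alcohol.

Step 19
Reactants: 22 C14 tetraenynol
Product: 23 C14 phosphonium bromide
Conditions: PPh3·HBr, MeOH, rt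
Reagents that add atoms: triphenylphosphine hydrobromide, [Br-].c1ccc(cc1)[PH+](c1ccccc1)c1ccccc1
Why: Triphenylphosphine hydrobromide converts polyene allylic alcohols into primary phosphonium salts (ionisation to the delocalised cation, capture at the terminal carbon), the standard entry to carotenoid Wittig salts.

Step 20
Reactants: 23 C14 phosphonium bromide; 17 furanoid C15 aldehyde
Product: 26 all-E C29 polyenyne, via phosphorus ylide 24 (not isolated), via 11'Z isomer 25 (not isolated)
Conditions: NaN(SiMe3)2 (1.0 equiv), THF, −78 °C; then 17, −78 → 0 °C; then n-heptane, 80 °C, dark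
Reagents that add atoms: none
Why: Wittig olefination of a semi-stabilised polyenyl ylide forms C11'=C12'; the aldehyde is added to the preformed ylide at low temperature so that no free base can remove the γ-hydrogen at C8', and the hindered 11'Z isomer should relax thermally to all-E.

Step 21
Reactants: 26 all-E C29 polyenyne; 9 ring A ethynyl diol
Product: 30 bis-TBS latochrome, via titanium alkyne complex 27 (not isolated), via dilithium dialkoxide 28 (not isolated), via titanacyclopentadiene 29 (not isolated)
Conditions: 26 (1.0 equiv), Ti(OiPr)4 (1.05 equiv), c-C5H9MgCl (2.1 equiv), toluene/Et2O, −78 → −35 °C; then 28 [from 9 (1.5 equiv), n-BuLi (3.0 equiv), THF, −78 °C], −78 → 0 °C; then aqueous NaHCO3, 0 °C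
Reagents that add atoms: none
Why: Proposed new method: divalent titanium generated from Ti(OiPr)4 and two equivalents of c-C5H9MgCl should bind the C9≡C10 triple bond of 26 as titanacyclopropene 27, exchange of an isopropoxide for the C5 alkoxide of 28 then brings the C7≡C8 triple bond to the metal, syn insertion into the Ti–C9 bond gives titanacyclopentadiene 29 and protonolysis of its two Ti–C bonds with retention releases the diene; the closest known reaction type is the alkoxide-directed, titanium alkoxide-mediated reductive cross-coupling of an internal alkyne with a second alkyne to stereodefined 1,3-dienes, which has been run on conjugated enynes and with terminal alkynes as the inserting partner but not on a carotenoid-length polyenyne or with a terminal alkyne as the tethered partner. No ring of the product is closed; the only rings formed are the transient titanacyclopentadiene (oxidative cyclisation of two alkynes on titanium) and its fused five-membered Ti–O–C5–C6–C7 chelate. No stereocentre is created, but both new double bonds are fixed by the metallacycle: Ti and the new C–C bond are cis on each alkyne, so after protonolysis C6 and C9 are trans on C7=C8 and C8 and C11 are trans on C9=C10. The step needs regiocontrol at both alkynes: at ring A the cis C5 alkoxide can chelate only when titanium sits on C7 and the fully substituted C6 prefers the position next to the metal, so the bond forms at terminal C8, and at the other alkyne the small methyl on C9 and the conjugating polyenyl group on C10 direct the bond to C9. It also needs chemoselectivity for the alkyne over the conjugated hexaene and over proton transfer from the terminal C–H, which should be secured by the stronger binding of alkynes to divalent titanium, by exact stoichiometry at −78 to −30 °C and by fast intramolecular insertion once the alkoxide is bound. The C6 oxygen stays as a lithium alkoxide, a leaving group too poor for β-elimination to an allene.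

Step 22
Reactants: 30 bis-TBS latochrome
Product: 31 target tetrol
Conditions: n-Bu4NF (4 equiv), THF, 0 °C → rt
Reagents that add atoms: none
Why: Fluoride cleaves both secondary silyl ethers under basic conditions that should spare the acid-sensitive ring C, the allylic tertiary diol and the polyene.

**Compound list**

1 | (4R,6R)-4-hydroxy-2,2,6-trimethylcyclohexan-1-one ((4R,6R)-actinol) | O=C1C(C)(C)C[C@H](O)C[C@H]1C | starting material
2 | (4R,6R)-4-(tert-butyldimethylsilyloxy)-2,2,6-trimethylcyclohexan-1-one | O=C1C(C)(C)C[C@H](O[Si](C)(C)C(C)(C)C)C[C@H]1C | intermediate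
3 | (4R)-4-(tert-butyldimethylsilyloxy)-2,6,6-trimethylcyclohex-1-en-1-yl trifluoromethanesulfonate | CC1=C(OS(=O)(=O)C(F)(F)F)C(C)(C)C[C@H](O[Si](C)(C)C(C)(C)C)C1 | intermediate
4 | methyl (4R)-4-(tert-butyldimethylsilyloxy)-2,6,6-trimethylcyclohex-1-ene-1-carboxylate | CC1=C(C(=O)OC)C(C)(C)C[C@H](O[Si](C)(C)C(C)(C)C)C1 | intermediate
5 | [(4R)-4-(tert-butyldimethylsilyloxy)-2,6,6-trimethylcyclohex-1-en-1-yl]methanol | CC1=C(CO)C(C)(C)C[C@H](O[Si](C)(C)C(C)(C)C)C1 | intermediate
6 | syn epoxy alcohol: [4-(tert-butyldimethylsilyloxy)-2,2,6-trimethyl-7-oxabicyclo[4.1.0]heptan-1-yl]methanol, oxirane oxygen cis to the silyloxy group | OC[C@]12O[C@@]1(C)C[C@@H](O[Si](C)(C)C(C)(C)C)CC2(C)C | intermediate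
7 | syn epoxy aldehyde: 4-(tert-butyldimethylsilyloxy)-2,2,6-trimethyl-7-oxabicyclo[4.1.0]heptane-1-carbaldehyde, oxirane oxygen cis to the silyloxy group | O=C[C@]12O[C@@]1(C)C[C@@H](O[Si](C)(C)C(C)(C)C)CC2(C)C | intermediate
8 | syn alkynyl oxirane: 1-ethynyl-4-(tert-butyldimethylsilyloxy)-2,2,6-trimethyl-7-oxabicyclo[4.1.0]heptane, oxirane oxygen cis to the silyloxy group | C#C[C@]12O[C@@]1(C)C[C@@H](O[Si](C)(C)C(C)(C)C)CC2(C)C | intermediate
9 | ring A fragment: (1S,2R,4S)-4-(tert-butyldimethylsilyloxy)-1-ethynyl-2,6,6-trimethylcyclohexane-1,2-diol (carotenoid 3S,5R,6R pattern; 5-OH trans to 6-OH and cis to ethynyl) | C#C[C@@]1(O)C(C)(C)C[C@H](O[Si](C)(C)C(C)(C)C)C[C@@]1(C)O | intermediate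
10 | anti epoxy alcohol: [4-(tert-butyldimethylsilyloxy)-2,2,6-trimethyl-7-oxabicyclo[4.1.0]heptan-1-yl]methanol, oxirane oxygen trans to the silyloxy group | OC[C@@]12O[C@]1(C)C[C@@H](O[Si](C)(C)C(C)(C)C)CC2(C)C | intermediate
11 | anti epoxy aldehyde: 4-(tert-butyldimethylsilyloxy)-2,2,6-trimethyl-7-oxabicyclo[4.1.0]heptane-1-carbaldehyde, oxirane oxygen trans to the silyloxy group | O=C[C@@]12O[C@]1(C)C[C@@H](O[Si](C)(C)C(C)(C)C)CC2(C)C | intermediate
12 | anti alkynyl oxirane: 1-ethynyl-4-(tert-butyldimethylsilyloxy)-2,2,6-trimethyl-7-oxabicyclo[4.1.0]heptane, oxirane oxygen trans to the silyloxy group | C#C[C@@]12O[C@]1(C)C[C@@H](O[Si](C)(C)C(C)(C)C)CC2(C)C | intermediate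
13 | ethyl but-2-ynoate | CC#CC(=O)OCC | starting material
14 | epoxy enynoate: ethyl (2E)-3-methyl-5-[anti oxirane ring of 12]pent-2-en-4-ynoate | CCOC(=O)/C=C(\C)C#C[C@@]12O[C@]1(C)C[C@@H](O[Si](C)(C)C(C)(C)C)CC2(C)C | intermediate
15 | allenic diol: (2E)-3-methyl-5-[4-(tert-butyldimethylsilyloxy)-2-hydroxy-2,6,6-trimethylcyclohexylidene]penta-2,4-dien-1-ol, (R) allene axis, tertiary OH trans to the silyloxy group, H8' on the face of that OH | OC/C=C(\C)[CH]=[C@@]=C1C(C)(C)C[C@H](O[Si](C)(C)C(C)(C)C)C[C@@]1(C)O | intermediate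
16 | (2E)-3-[(2S,6S,7aR)-6-(tert-butyldimethylsilyloxy)-4,4,7a-trimethyl-2,4,5,6,7,7a-hexahydro-1-benzofuran-2-yl]but-2-en-1-ol | OC/C=C(\C)[C@@H]1C=C2C(C)(C)C[C@H](O[Si](C)(C)C(C)(C)C)C[C@@]2(C)O1 | intermediate
17 | (2E)-3-[(2S,6S,7aR)-6-(tert-butyldimethylsilyloxy)-4,4,7a-trimethyl-2,4,5,6,7,7a-hexahydro-1-benzofuran-2-yl]but-2-enal | O=C/C=C(\C)[C@@H]1C=C2C(C)(C)C[C@H](O[Si](C)(C)C(C)(C)C)C[C@@]2(C)O1 | intermediate
18 | 1-bromobut-2-yne | CC#CCBr | starting material
19 | diethyl but-2-yn-1-ylphosphonate | CC#CCP(=O)(OCC)OCC | intermediate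
20 | (2E,4E,6E)-2,7-dimethylocta-2,4,6-trienedial (C10 dialdehyde) | O=C/C(C)=C/C=C/C=C(C)/C=O | starting material
21 | (2E,4E,6E,8E)-2,7-dimethyldodeca-2,4,6,8-tetraen-10-ynal | CC#C/C=C/C(C)=C/C=C/C=C(\C)C=O | intermediate
22 | (2E,4E,6E,8E)-2,7-dimethyldodeca-2,4,6,8-tetraen-10-yn-1-ol | CC#C/C=C/C(C)=C/C=C/C=C(\C)CO | intermediate
23 | [(2E,4E,6E,8E)-2,7-dimethyldodeca-2,4,6,8-tetraen-10-yn-1-yl]triphenylphosphonium bromide | CC#C/C=C/C(C)=C/C=C/C=C(\C)C[P+](c1ccccc1)(c1ccccc1)c1ccccc1.[Br-] | intermediate
24 | phosphorus ylide of 23 (not isolated) | CC#C/C=C/C(C)=C/C=C/C=C(\C)C=P(c1ccccc1)(c1ccccc1)c1ccccc1 | intermediate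
25 | 11'Z isomer of 26 (not isolated) | CC#C/C=C/C(C)=C/C=C/C=C(C)/C=C\C=C(/C)[C@@H]1C=C2C(C)(C)C[C@H](O[Si](C)(C)C(C)(C)C)C[C@@]2(C)O1 | intermediate
26 | C29 polyenyne: (2S,6S,7aR)-6-(tert-butyldimethylsilyloxy)-2-[(2E,4E,6E,8E,10E,12E)-6,11-dimethylhexadeca-2,4,6,8,10,12-hexaen-14-yn-2-yl]-4,4,7a-trimethyl-2,4,5,6,7,7a-hexahydro-1-benzofuran | CC#C/C=C/C(C)=C/C=C/C=C(C)/C=C/C=C(\C)[C@@H]1C=C2C(C)(C)C[C@H](O[Si](C)(C)C(C)(C)C)C[C@@]2(C)O1 | intermediate
27 | titanium alkyne complex of 26: diisopropoxytitanacyclopropene on C9/C10 (not isolated) | CC1=C(/C=C/C(C)=C/C=C/C=C(C)/C=C/C=C(\C)[C@@H]2C=C3C(C)(C)C[C@H](O[Si](C)(C)C(C)(C)C)C[C@@]3(C)O2)[Ti]1(OC(C)C)OC(C)C | intermediate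
28 | dilithium 5,6-dialkoxide of 9 (not isolated) | C#C[C@@]1(O[Li])C(C)(C)C[C@H](O[Si](C)(C)C(C)(C)C)C[C@@]1(C)O[Li] | intermediate
29 | titanacyclopentadiene: Ti bonded to C7 and C10, chelated by the C5 oxygen, one isopropoxide left, C6–OLi (not isolated) | C1(=CC(C)=C(/C=C/C(C)=C/C=C/C=C(C)/C=C/C=C(\C)[C@@H]4C=C5C(C)(C)C[C@H](O[Si](C)(C)C(C)(C)C)C[C@@]5(C)O4)[Ti]1(OC(C)C)O2)[C@@]3(O[Li])C(C)(C)C[C@H](O[Si](C)(C)C(C)(C)C)C[C@]32C | intermediate
30 | (3S,5R,6R,3'S,5'R,8'S)-3,3'-bis(tert-butyldimethylsilyloxy)-5',8'-epoxy-5,6,5',8'-tetrahydro-β,β-carotene-5,6-diol | CC(/C=C/C=C(C)/C=C/[C@@]1(O)C(C)(C)C[C@H](O[Si](C)(C)C(C)(C)C)C[C@@]1(C)O)=C\C=C\C=C(C)\C=C\C=C(/C)[C@@H]1C=C2C(C)(C)C[C@H](O[Si](C)(C)C(C)(C)C)C[C@@]2(C)O1 | intermediate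
31 | (3S,5R,6R,3'S,5'R,8'S)-5',8'-epoxy-5,6,5',8'-tetrahydro-β,β-carotene-3,5,6,3'-tetrol (CNP0210286.3) | CC(/C=C/C=C(C)/C=C/[C@@]1(O)C(C)(C)C[C@H](O)C[C@@]1(C)O)=C\C=C\C=C(C)\C=C\C=C(/C)[C@@H]1C=C2C(C)(C)C[C@H](O)C[C@@]2(C)O1 | target

**Step count and risks**

Total step count: 22. Longest linear sequence: 14 steps (1–4, 9–15, 20, 21, 22).

Three steps most likely to fail:

Step 21 (key step). What may go wrong: divalent titanium may complex or reduce the conjugated hexaene instead of staying on the alkyne, the terminal C–H may protonate the titanacyclopropene before insertion, or insertion may occur with the wrong orientation. The fallback makes the same bond by palladium chemistry after separate hydrometallation of the two alkynes. Setting out from 9, palladium-catalysed hydrostannation (n-Bu3SnH, PdCl2(PPh3)2, THF, 0 °C) should give the (E)-vinylstannane F1. Setting out from 26, hydrozirconation with Cp2Zr(H)Cl (THF, rt, dark; zirconium to the methyl-bearing C9) followed by N-iodosuccinimide at −78 °C should give the (9E)-9-iodo polyene F2. Stille coupling of F1 and F2 (Pd2(dba)3, AsPh3, DMF, rt) comes back to the route at 30.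

Step 14. What may go wrong: the axis-to-centre transfer may erode through a gold-bound allyl cation that can rotate, or the vinylallene may undergo carbocyclisation instead of O-attack. The fallback replaces π-acid catalysis by stoichiometric halocyclisation. Setting out from 15, iodoetherification with N-iodosuccinimide (NaHCO3, CH2Cl2, −40 °C; anti addition of oxygen and iodine across C7'=C8' in the ring plane, so the C8' substituents keep their faces) should give the 3-iodo-2,5-dihydrofuran F3. Palladium-catalysed hydrodeiodination (Pd(PPh3)4, n-Bu3SnH, THF, rt) comes back to the route at 16.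

Step 8. What may go wrong: the oxirane may open at the propargylic carbon or through a free cation with partial retention, and the silyl ether may be lost in acid. The fallback opens the oxirane earlier, under chelation control. Setting out from 6, Ti(OiPr)4-mediated opening with benzoic acid at the oxirane carbon remote from the carbinol (C5), with inversion, should give the C5 benzoate triol F4. Selective oxidation of the primary alcohol (TEMPO, PhI(OAc)2, CH2Cl2) gives the α-hydroxy aldehyde F5. Ohira–Bestmann alkynylation in K2CO3/MeOH, followed by NaOMe in the same pot to cleave the benzoate, comes back to the route at 9.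

Further compounds
F1 | step 21 | (1R,2R,4S)-4-(tert-butyldimethylsilyloxy)-2,6,6-trimethyl-1-[(E)-2-(tributylstannyl)ethenyl]cyclohexane-1,2-diol | CCCC[Sn](CCCC)(CCCC)/C=C/[C@@]1(O)C(C)(C)C[C@H](O[Si](C)(C)C(C)(C)C)C[C@@]1(C)O
F2 | step 21 | (9E)-9-iodo C29 polyene: (2S,6S,7aR)-6-(tert-butyldimethylsilyloxy)-2-[(2E,4E,6E,8E,10E,12E,14E)-15-iodo-6,11-dimethylhexadeca-2,4,6,8,10,12,14-heptaen-2-yl]-4,4,7a-trimethyl-2,4,5,6,7,7a-hexahydro-1-benzofuran | C/C(I)=C\C=C\C(C)=C\C=C\C=C(C)\C=C\C=C(/C)[C@@H]1C=C2C(C)(C)C[C@H](O[Si](C)(C)C(C)(C)C)C[C@@]2(C)O1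
F3 | step 14 | 3-iodo analogue of 16: (2E)-3-[6-(tert-butyldimethylsilyloxy)-3-iodo-4,4,7a-trimethyl-2,4,5,6,7,7a-hexahydro-1-benzofuran-2-yl]but-2-en-1-ol, ring stereochemistry as in 16 | OC/C=C(\C)[C@@H]1C(I)=C2C(C)(C)C[C@H](O[Si](C)(C)C(C)(C)C)C[C@@]2(C)O1
F4 | step 8 | C5 benzoate triol: 4-(tert-butyldimethylsilyloxy)-2-hydroxy-2-(hydroxymethyl)-1,3,3-trimethylcyclohexyl benzoate, ring stereochemistry as in 9 | OC[C@@]1(O)C(C)(C)C[C@H](O[Si](C)(C)C(C)(C)C)C[C@@]1(C)OC(=O)c1ccccc1
F5 | step 8 | α-hydroxy aldehyde: 4-(tert-butyldimethylsilyloxy)-2-formyl-2-hydroxy-1,3,3-trimethylcyclohexyl benzoate, ring stereochemistry as in 9 | O=C[C@@]1(O)C(C)(C)C[C@H](O[Si](C)(C)C(C)(C)C)C[C@@]1(C)OC(=O)c1ccccc1
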